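**Retrosynthetic overview**
1. Glaucolide L 13 ⇒ 8α,13-diol 10: the C8 methacrylate is installed last, with the primary 13-OH masked in the same pot as a silyl ether.
2. Diol 10 ⇒ ene-dione 7: the C13–O bond comes from photoenolisation of the C8 ketone with O2 trapping (key photochemical step); the C8 stereocentre comes from 1,2-reduction.
3. Ene-dione 7 ⇒ butenolide 5: the C8 carbonyl oxygen is introduced by mediated anodic allylic C–H oxidation.
4. 5 ⇒ 2 ⇒ parthenolide 1: C1–O and C10–H by hydroboration then Mitsunobu inversion; the butenolide by exo-to-endo alkene isomerisation.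
5. Ring order: the ten-membered carbocycle, the 4,5-epoxide and the 12,6-lactone (with C4, C5, C6) are all bought in parthenolide; no ring is formed in the route.

Assumption: germacrane numbering is used, the target SMILES is read as (1S,4R,5R,6S,8S,10S) (1α-OAc, 10β-Me, 4α,5β-epoxide, 6α-O, 8α-O), and parthenolide is taken as a purchasable bulk natural product.

Step 1
Reactants: 1 parthenolide
Product: 2 (4R,5R,6S)-4,5-epoxygermacra-1(10)E,7(11)-dien-12,6-olide
Conditions: RhH(CO)(PPh3)3 (5 mol%), toluene, 80 °C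
Reagents that add atoms: none
Why: Metal-hydride alkene isomerisation: the rhodium hydride adds across the acrylate-type exocyclic alkene (H to C13, Rh to C11) and β-hydride elimination of H-7 gives the more stable tetrasubstituted conjugated butenolide, while the trisubstituted 1(10)-alkene and the epoxide are left alone; C7 becomes sp2 and C4, C5, C6 are retained.

Step 2
Reactants: 2 (4R,5R,6S)-4,5-epoxygermacra-1(10)E,7(11)-dien-12,6-olide
Product: 4 (1R,4R,5R,6S,10S)-4,5-epoxy-1-hydroxygermacr-7(11)-en-12,6-olide, via C1-alkylborane 3 (not isolated)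
Conditions: BH3·SMe2, THF, 0 °C; then 30% H2O2, pH 7 phosphate buffer, MeOH, 0 °C → rt
Reagents that add atoms: borane–dimethyl sulfide, C[S+](C)[BH3-] (boron stays only in 3); hydrogen peroxide, OO
Why: Brown hydroboration–oxidation: the electron-poor tetrasubstituted butenolide alkene is inert, boron goes to the less substituted C1 and H to C10 in a syn addition from the exposed peripheral face of the E-1(10)-alkene (the face used by epoxidation and singlet-oxygen ene reactions of parthenolide-type germacranolides), which sets 10S (10β-Me) and, after stereoretentive C–B oxidation, the 1β-alcohol (1R), both controlled by the purchased C4–C6 centres.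

Step 3
Reactants: 4 (1R,4R,5R,6S,10S)-4,5-epoxy-1-hydroxygermacr-7(11)-en-12,6-olide
Product: 5 (1S,4R,5R,6S,10S)-1-acetoxy-4,5-epoxygermacr-7(11)-en-12,6-olide
Conditions: PPh3, DIAD, AcOH, toluene, 0 °C → rt
Reagents that add atoms: acetic acid, CC(=O)O
Why: Mitsunobu esterification: SN2 displacement of the oxyphosphonium by acetate inverts C1 to the required 1α (1S) acetate under near-neutral conditions that spare the base-labile butenolide γ-H/epoxide array.

Step 4
Reactants: 5 (1S,4R,5R,6S,10S)-1-acetoxy-4,5-epoxygermacr-7(11)-en-12,6-olide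
Product: 7 (1S,4R,5R,6S,10S)-1-acetoxy-4,5-epoxy-8-oxogermacr-7(11)-en-12,6-olide, via 8-tert-butylperoxide 6 (not isolated)
Conditions: N-hydroxytetrachlorophthalimide (20 mol%), pyridine, tBuOOH, LiClO4, acetone, RVC anode/Ni cathode, constant current, rt
Reagents that add atoms: tert-butyl hydroperoxide, CC(C)(C)OO
Why: Mediated anodic allylic C–H oxidation: the anodically generated phthalimide N-oxyl abstracts a hydrogen from the only unhindered allylic methylene (C8, γ to the lactone carbonyl), the allyl radical is capped by tert-butylperoxyl at its less hindered C8 end, and peroxide 6 collapses (Kornblum–DeLaMare-type elimination with pyridine) to the ene-dione; the C8–O bond forms in the electrolysis and no stereocentre is touched.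

Step 5
Reactants: 7 (1S,4R,5R,6S,10S)-1-acetoxy-4,5-epoxy-8-oxogermacr-7(11)-en-12,6-olide
Product: 10 (1S,4R,5R,6S,8S,10S)-1-acetoxy-4,5-epoxy-8,13-dihydroxygermacr-7(11)-en-12,6-olide, via photodienol 8 (not isolated), via 13-hydroperoxide 9 (not isolated)
Conditions: O2, TPP (1 mol%), hv (365 nm + 525 nm LEDs), CH2Cl2, −40 °C; then MeOH, CeCl3·7H2O, NaBH4, −78 °C
Reagents that add atoms: dioxygen, O=O
Why: Proposed new method: 365 nm n,π* excitation of the cross-conjugated 2-ene-1,4-dicarbonyl lets the C8 carbonyl oxygen take a C13 hydrogen through a six-membered transition state (C13 and C8 are held cis on the butenolide alkene), giving the s-cis-locked, o-quinodimethane-like dienol 8, which singlet oxygen (TPP, green light) traps at its nucleophilic C13 terminus with return of the enol proton to give γ-hydroperoxy enone 9 and so the new C13–O bond; the closest known reactions are photoenolisation/photodeconjugation of Z-γ-H enones and O2 trapping of o-alkylaryl-ketone photoenols, not shown for aliphatic butenolide ene-diones; the in-flask Luche reduction then cleaves the O–O bond and delivers hydride 1,2 to C8 from the β-face (syn to H-6, away from the C9–C5 chain that lies on the α-side of the butenolide plane), setting 8S (8α-OH).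

Step 6
Reactants: 10 (1S,4R,5R,6S,8S,10S)-1-acetoxy-4,5-epoxy-8,13-dihydroxygermacr-7(11)-en-12,6-olide
Product: 12 (1S,4R,5R,6S,8S,10S)-1-acetoxy-13-(tert-butyldimethylsilyloxy)-4,5-epoxy-8-methacryloyloxygermacr-7(11)-en-12,6-olide, via 13-O-TBS diol 11 (not isolated)
Conditions: TBSCl, imidazole, CH2Cl2, −20 → 0 °C; then methacrylic anhydride, DMAP, pyridine, 0 °C → rt
Reagents that add atoms: tert-butyldimethylsilyl chloride, CC(C)(C)[Si](C)(C)Cl; methacrylic anhydride, C=C(C)C(=O)OC(=O)C(C)=C
Why: Chemoselective silylation followed by DMAP-catalysed (Steglich-type) acyl transfer: TBSCl/imidazole takes only the unhindered primary allylic 13-OH, so the anhydride esterifies the remaining secondary 8α-OH with retention, and only weak amine bases are present, which avoids E1cB epoxide opening from C6 and lactone migration.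

Step 7
Reactants: 12 (1S,4R,5R,6S,8S,10S)-1-acetoxy-13-(tert-butyldimethylsilyloxy)-4,5-epoxy-8-methacryloyloxygermacr-7(11)-en-12,6-olide
Product: 13 glaucolide L
Conditions: HF·pyridine, pyridine, THF, 0 °C → rt
Reagents that add atoms: none
Why: Fluoride-mediated desilylation: pyridine-buffered HF cleaves the primary Si–O bond (driven by the Si–F bond) without epoxide opening, acyl migration or ester cleavage, and no stereocentre is touched.

**Compound list**
1 | parthenolide, (4R,5R,6S,7S)-4,5-epoxygermacra-1(10)E,11(13)-dien-12,6-olide | C1C/C(C)=C/CC[C@@]2(C)O[C@@H]2[C@H]2OC(=O)C(=C)[C@H]12 | starting material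
2 | (4R,5R,6S)-4,5-epoxygermacra-1(10)E,7(11)-dien-12,6-olide (endocyclic butenolide isomer of 1) | C1C/C(C)=C/CC[C@@]2(C)O[C@@H]2[C@H]2OC(=O)C(C)=C12 | intermediate
3 | (1R,4R,5R,6S,10S)-1-boranyl-4,5-epoxygermacr-7(11)-en-12,6-olide (monoalkylborane, not isolated) | C1C[C@H](C)[C@H](B)CC[C@@]2(C)O[C@@H]2[C@H]2OC(=O)C(C)=C12 | intermediate
4 | (1R,4R,5R,6S,10S)-4,5-epoxy-1-hydroxygermacr-7(11)-en-12,6-olide (1β-OH, 10β-Me) | C1C[C@H](C)[C@H](O)CC[C@@]2(C)O[C@@H]2[C@H]2OC(=O)C(C)=C12 | intermediate
5 | (1S,4R,5R,6S,10S)-1-acetoxy-4,5-epoxygermacr-7(11)-en-12,6-olide (1α-OAc) | C1C[C@H](C)[C@@H](OC(C)=O)CC[C@@]2(C)O[C@@H]2[C@H]2OC(=O)C(C)=C12 | intermediate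
6 | 8-(tert-butylperoxy) derivative of 5, C8 epimers (not isolated) | CC(C)(C)OOC1C[C@H](C)[C@@H](OC(C)=O)CC[C@@]2(C)O[C@@H]2[C@H]2OC(=O)C(C)=C12 | intermediate
7 | (1S,4R,5R,6S,10S)-1-acetoxy-4,5-epoxy-8-oxogermacr-7(11)-en-12,6-olide (ene-dione) | O=C1C[C@H](C)[C@@H](OC(C)=O)CC[C@@]2(C)O[C@@H]2[C@H]2OC(=O)C(C)=C12 | intermediate
8 | (1S,4R,5R,6S,7E,10S)-1-acetoxy-4,5-epoxy-8-hydroxygermacra-7,11(13)-dien-12,6-olide (photodienol, enol OH syn to C11, not isolated) | O/C=1C[C@H](C)[C@@H](OC(C)=O)CC[C@@]2(C)O[C@@H]2[C@H]2OC(=O)C(=C)/C=12 | intermediate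
9 | (1S,4R,5R,6S,10S)-1-acetoxy-4,5-epoxy-13-hydroperoxy-8-oxogermacr-7(11)-en-12,6-olide (not isolated) | O=C1C[C@H](C)[C@@H](OC(C)=O)CC[C@@]2(C)O[C@@H]2[C@H]2OC(=O)C(COO)=C12 | intermediate
10 | (1S,4R,5R,6S,8S,10S)-1-acetoxy-4,5-epoxy-8,13-dihydroxygermacr-7(11)-en-12,6-olide | O[C@H]1C[C@H](C)[C@@H](OC(C)=O)CC[C@@]2(C)O[C@@H]2[C@H]2OC(=O)C(CO)=C12 | intermediate
11 | 13-O-tert-butyldimethylsilyl ether of 10 (not isolated) | O[C@H]1C[C@H](C)[C@@H](OC(C)=O)CC[C@@]2(C)O[C@@H]2[C@H]2OC(=O)C(CO[Si](C)(C)C(C)(C)C)=C12 | intermediate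
12 | (1S,4R,5R,6S,8S,10S)-1-acetoxy-13-(tert-butyldimethylsilyloxy)-4,5-epoxy-8-methacryloyloxygermacr-7(11)-en-12,6-olide | C=C(C)C(=O)O[C@H]1C[C@H](C)[C@@H](OC(C)=O)CC[C@@]2(C)O[C@@H]2[C@H]2OC(=O)C(CO[Si](C)(C)C(C)(C)C)=C12 | intermediate
13 | glaucolide L, (1S,4R,5R,6S,8S,10S)-1-acetoxy-4,5-epoxy-13-hydroxy-8-methacryloyloxygermacr-7(11)-en-12,6-olide | C=C(C)C(=O)O[C@H]1C[C@H](C)[C@@H](OC(C)=O)CC[C@@]2(C)O[C@@H]2[C@H]2OC(=O)C(CO)=C12 | target

**Totals**
Total step count: 7. Longest linear sequence: 7 steps (fully linear from 1).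

**Steps most likely to fail**

Step 5, the new photo-oxygenation. The ring may hold the C8 carbonyl turned away from C13, the dienol may reketonise before it is trapped, or 9 may be oxidised further. The fallback uses known chemistry, sets out from 7 and returns at 10. Wohl–Ziegler bromination of the enone γ-methyl group (NBS, AIBN, PhCF3, 75 °C) gives the 13-bromo ene-dione F1. Silver-assisted hydrolysis (Ag2CO3, acetone/H2O, rt) gives the 13-hydroxy ene-dione F2. Luche reduction (NaBH4, CeCl3·7H2O, MeOH, −78 °C) then gives diol 10.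

Step 4, the anodic allylic oxidation. The N-oxyl may abstract the C6 hydrogen instead, the peroxyl may add at C11, or the electron-poor γ-methylene may not react. The fallback sets out from 5 and returns at 7. Riley allylic hydroxylation (SeO2, dioxane, 80 °C; ene reaction with selenium at C11, then a [2,3]-shift that puts oxygen on C8) gives the 8-hydroxy butenolide F3 as either C8 epimer. Oxidation with Dess–Martin periodinane (NaHCO3, CH2Cl2, 0 °C) gives ene-dione 7.

Step 3, the Mitsunobu inversion. The ring carbinol next to C10 may eliminate or react with retention. The fallback sets out from 4 and returns at 5, inverting by oxidation and reduction instead of displacement. Dess–Martin periodinane (NaHCO3, CH2Cl2) gives the 1-ketone F4. NaBH4 (MeOH, −40 °C), with hydride entering from the peripheral β-face, gives the 1α-alcohol F5. Ac2O, DMAP and pyridine then give acetate 5.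

Further compounds
F1 | step 5 | (1S,4R,5R,6S,10S)-1-acetoxy-13-bromo-4,5-epoxy-8-oxogermacr-7(11)-en-12,6-olide | O=C1C[C@H](C)[C@@H](OC(C)=O)CC[C@@]2(C)O[C@@H]2[C@H]2OC(=O)C(CBr)=C12
F2 | step 5 | (1S,4R,5R,6S,10S)-1-acetoxy-4,5-epoxy-13-hydroxy-8-oxogermacr-7(11)-en-12,6-olide | O=C1C[C@H](C)[C@@H](OC(C)=O)CC[C@@]2(C)O[C@@H]2[C@H]2OC(=O)C(CO)=C12
F3 | step 4 | (1S,4R,5R,6S,10S)-1-acetoxy-4,5-epoxy-8-hydroxygermacr-7(11)-en-12,6-olide (C8 epimers) | OC1C[C@H](C)[C@@H](OC(C)=O)CC[C@@]2(C)O[C@@H]2[C@H]2OC(=O)C(C)=C12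
F4 | step 3 | (4R,5R,6S,10S)-4,5-epoxy-1-oxogermacr-7(11)-en-12,6-olide | C1C[C@H](C)C(=O)CC[C@@]2(C)O[C@@H]2[C@H]2OC(=O)C(C)=C12
F5 | step 3 | (1S,4R,5R,6S,10S)-4,5-epoxy-1-hydroxygermacr-7(11)-en-12,6-olide (1α-OH) | C1C[C@H](C)[C@@H](O)CC[C@@]2(C)O[C@@H]2[C@H]2OC(=O)C(C)=C12
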